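The route rests on cutting C7–C8 (C1 = OCH2) inside the featureless C2–C19 methylene run that separates the benzoate ring from stereocentre C20. The key step is a nickel hydride reductive hydroalkylation that joins three components in one operation: silane hydride goes to C9 and the ester-bearing C1–C7 chain goes to C8. Its precursors are (S)-13-methylpentadec-1-ene, whose vinyl group is C8=C9 and whose C20 comes from the chiral pool, and 7-bromoheptyl 2,3-bis(benzyloxy)benzoate. The step exploits the unbranched chain: reversible β-hydride elimination funnels any olefin positional isomers back to the primary C8–nickel species, while ester, arene and remote C20 stay untouched. Hydrogenolysis of both catechol benzyl ethers finishes.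

Key step: step 3

Remark: the alkyl chain is numbered from the ester OCH2 (C1) to the terminal methyl (C22). The stereocentre C20 is S. 2,3-Bis(benzyloxy)benzoic acid is taken as a catalogue compound.

Step 1
Reactants: 1 (S)-1-bromo-2-methylbutane; 2 11-bromoundec-1-ene
Product: 4 (S)-13-methylpentadec-1-ene, via (S)-2-methylbutylmagnesium bromide 3 (not isolated)
Conditions: 1 (1.4 equiv), Mg, THF, 40 °C; then 2, Li2CuCl4 (3 mol %), THF, −20 °C → rt
Reagents that add atoms: magnesium, [Mg] (held by 3 only; it does not remain in 4)
Why: The copper-catalysed Grignard–alkyl halide cross-coupling (Kochi–Tamura coupling with Li2CuCl4) of a primary Grignard reagent with an unhindered primary bromide is reliable, leaves the terminal olefin alone and never touches the stereocentre β to magnesium, so the S configuration of the chiral-pool bromide becomes C20 of the target.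

Step 2
Reactants: 5 2,3-bis(benzyloxy)benzoic acid; 6 7-bromoheptan-1-ol
Product: 7 7-bromoheptyl 2,3-bis(benzyloxy)benzoate
Conditions: DCC (1.1 equiv), DMAP (10 mol %), CH2Cl2, 0 °C → rt
Reagents that add atoms: none
Why: The Steglich esterification activates the ortho-substituted acid as its O-acylisourea and acylpyridinium ion, which the primary alcohol intercepts under neutral conditions that leave the primary bromide and the benzyl ethers untouched.

Step 3
Reactants: 4 (S)-13-methylpentadec-1-ene (1.5 equiv); 7 7-bromoheptyl 2,3-bis(benzyloxy)benzoate
Product: 9 (S)-20-methyldocosyl 2,3-bis(benzyloxy)benzoate, via 7-iodoheptyl 2,3-bis(benzyloxy)benzoate 8 (not isolated)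
Conditions: NiBr2·diglyme (10 mol %), 4,4'-di-tert-butyl-2,2'-bipyridine (15 mol %), (EtO)2MeSiH (2.5 equiv), Na2CO3 (2 equiv), NaI (0.5 equiv), DMA, 30 °C
Reagents that add atoms: sodium iodide, [Na+].[I-] (its iodine sits in 8 only; 9 takes up only hydrogen, from the silane)
Why: Halide exchange with NaI turns 7 into iodide 8, while (dtbbpy)Ni–H, formed from the nickel halide, the silane and carbonate, inserts the C8=C9 vinyl group of 4 in the anti-Markovnikov sense (H to C9, Ni to C8); a Ni(I) species abstracts iodine from 8, the primary C7 radical is captured by the C8–nickel complex, and reductive elimination from dialkylnickel(III) forms C7–C8. The closest known reaction type is the nickel-hydride-catalysed reductive hydroalkylation (olefin hydrocarbonation) of unactivated terminal alkenes with unactivated primary alkyl halides. No ring is closed and no stereocentre is made, so neither a mode of closure nor a controlling element is called for. Cross-coupling over homocoupling is the first selectivity needed, and it is secured by orthogonal activation: only the olefin of 4 can insert into Ni–H, and only the carbon–halogen bond of 7 or 8 can be opened by halogen-atom abstraction. Linear over branched coupling is the second, and the unbranched chain secures it, because insertion and β-hydride elimination are reversible and the unhindered primary C8–nickel species is the one that couples, so any internal olefin formed by chain walking is funnelled back to the same product. C20 lies ten methylene groups (C10–C19) away from the olefin and would be reached only by a long uphill walk through secondary alkylnickels, so its configuration should be safe, and the ester, the benzyl ethers and the arenes are inert to silane and low-valent nickel at 30 °C.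

Step 4
Reactants: 9 (S)-20-methyldocosyl 2,3-bis(benzyloxy)benzoate
Product: 10 gentiside B, (S)-20-methyldocosyl 2,3-dihydroxybenzoate
Conditions: H2 (1 atm), 10 % Pd/C, EtOAc–EtOH, rt
Reagents that add atoms: none
Why: Catalytic hydrogenolysis cleaves only the two benzylic C–O bonds of the aryl benzyl ethers, whereas the ester C1–O bond is not benzylic and the saturated chain with C20 offers nothing to reduce or epimerise.

Compound list
1 | (S)-1-bromo-2-methylbutane | CC[C@H](C)CBr | starting material
2 | 11-bromoundec-1-ene | C=CCCCCCCCCCBr | starting material
3 | (S)-2-methylbutylmagnesium bromide | CC[C@H](C)C[Mg]Br | intermediate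
4 | (S)-13-methylpentadec-1-ene | CC[C@H](C)CCCCCCCCCCC=C | intermediate
5 | 2,3-bis(benzyloxy)benzoic acid | OC(=O)c1cccc(OCc2ccccc2)c1OCc3ccccc3 | starting material
6 | 7-bromoheptan-1-ol | OCCCCCCCBr | starting material
7 | 7-bromoheptyl 2,3-bis(benzyloxy)benzoate | BrCCCCCCCOC(=O)c1cccc(OCc2ccccc2)c1OCc3ccccc3 | intermediate
8 | 7-iodoheptyl 2,3-bis(benzyloxy)benzoate | ICCCCCCCOC(=O)c1cccc(OCc2ccccc2)c1OCc3ccccc3 | intermediate
9 | (S)-20-methyldocosyl 2,3-bis(benzyloxy)benzoate | CC[C@H](C)CCCCCCCCCCCCCCCCCCCOC(=O)c1cccc(OCc2ccccc2)c1OCc3ccccc3 | intermediate
10 | gentiside B, (S)-20-methyldocosyl 2,3-dihydroxybenzoate | CC[C@H](C)CCCCCCCCCCCCCCCCCCCOC(=O)c1cccc(O)c1O | target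

Total step count: 4
Longest linear sequence: 3 (steps 1, 3, 4; equally steps 2, 3, 4)

Steps most likely to fail

Step 3. Hydrodehalogenation of the halide, homocoupling of the C7 radical, and hydrogenation or unproductive isomerisation of the olefin may outrun C–C bond formation and use up both partners. The fallback sets out from 4 and comes back at 9. Hydroboration of 4 with 9-BBN-H (THF, rt) should place boron on C8 and give B-[(S)-13-methylpentadecyl]-9-borabicyclo[3.3.1]nonane F1. In the same flask F1 would be coupled with bromide 7 in an alkyl–alkyl Suzuki–Miyaura reaction (Pd(OAc)2, PCy3, K3PO4·H2O, THF, rt). A preformed C8–B bond and a polar transmetalation then replace the hydride and radical manifold, and no hydride source is left that could reduce the bromide.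

Step 1. Wurtz-type homocoupling during formation of the β-branched Grignard reagent, and incomplete cross-coupling, may leave non-polar hydrocarbons and bromide that are hard to separate from the equally non-polar olefin. The fallback sets out from 1 and comes back at 4, passing through polar intermediates that can be purified by chromatography.
- Sodium benzenesulfinate (DMF, 80 °C) should convert 1 into (S)-(2-methylbutyl) phenyl sulfone F2.
- Deprotonation (n-BuLi, THF, −78 °C) and alkylation with 2 should give (13S)-13-methyl-12-(phenylsulfonyl)pentadec-1-ene F3. It forms as a mixture at C12, which is of no consequence.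
- Reductive desulfonylation (Na/Hg, Na2HPO4, MeOH–THF) erases C12 as a stereocentre and returns 4. The hydrogen at C13 is never acidified.

Step 4. Poisoning of palladium by traces of iodide or nickel carried over from step 3, together with poor solubility of the waxy substrate, may stall the reaction at the stage of partial debenzylation. The fallback sets out from 9 and comes back at 10 directly. It is a Lewis-acid debenzylation with BCl3 and pentamethylbenzene as cation scavenger (CH2Cl2, −78 °C), which needs no metal surface and spares the alkyl ester. New compounds on this way: none F0.

Further compounds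
F1 | step 3 | B-[(S)-13-methylpentadecyl]-9-borabicyclo[3.3.1]nonane | CC[C@H](C)CCCCCCCCCCCCB1C2CCCC1CCC2
F2 | step 1 | (S)-(2-methylbutyl) phenyl sulfone | CC[C@H](C)CS(=O)(=O)c1ccccc1
F3 | step 1 | (13S)-13-methyl-12-(phenylsulfonyl)pentadec-1-ene (both C12 epimers) | CC[C@H](C)C(CCCCCCCCCC=C)S(=O)(=O)c1ccccc1
F0 | step 4 | none | none
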